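**Retrosynthetic overview**

1. The target is the (2S)-flavanone; the last step only frees the C7 phenol from a triisopropylsilyl ether.
2. Ring C is a β-aryloxy ketone (O1–C2–C3–C4=O) whose C2 lies between O1 and ring B, which carries the chromene oxygen para to C2. C2 can therefore be held as an acetal carbon bonded to the C4 oxygen in a temporary 4-methylidene-1,3-benzodioxine ring (O1–C2–O3–C4–C4a–C8a), and an enantioconvergent Petasis–Ferrier rearrangement then swaps ring oxygen O3 for carbon C3 by forming the C2–C3 bond.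
3. The racemic enol acetal comes from methylenation of a 1,3-benzodioxin-4-one, itself the simple acetal union of a ring A salicylic acid with a ring B aldehyde.
4. Ring B aldehyde: 4-hydroxybenzaldehyde, ortho C-prenylation, then propargyl ether Claisen/electrocyclisation to the chromene. Ring A acid: methyl 2,4-dihydroxybenzoate, aromatic Claisen prenylation at C3, saponification, silylation.
5. Order of ring formation: chromene pyran ring (step 3), temporary dioxinone ring (step 9), ring C (step 11).

Key step: step 11

Remark on the chemistry: the target SMILES encodes the (2S) configuration. The acetal centre of the dioxine precursor is erased in the key step, so that precursor is made as the racemate. The sense of induction of the chiral anion in step 11 cannot be predicted and the catalyst antipode is assumed to be chosen accordingly.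

**Route**

Step 1
Reactants: 1 4-hydroxybenzaldehyde; 2 prenyl bromide (1-bromo-3-methylbut-2-ene)
Product: 3 4-hydroxy-3-(3-methylbut-2-en-1-yl)benzaldehyde
Conditions: 2 (1 equiv), 10% aq. KOH, 0 °C to rt
Reagents that add atoms: prenyl bromide 2, CC(C)=CCBr
Why: Ortho C-alkylation of a phenoxide in water, where solvation of the phenoxide oxygen disfavours O-alkylation, should give the mono-prenyl phenol because the para position is blocked by the formyl group and the two ortho positions are equivalent.

Step 2
Reactants: 3 4-hydroxy-3-(3-methylbut-2-en-1-yl)benzaldehyde; 4 3-chloro-3-methylbut-1-yne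
Product: 5 3-(3-methylbut-2-en-1-yl)-4-[(2-methylbut-3-yn-2-yl)oxy]benzaldehyde
Conditions: 4, K2CO3, KI, CuI (cat.), acetone, reflux
Reagents that add atoms: 3-chloro-3-methylbut-1-yne 4, CC(C)(Cl)C#C
Why: Copper-assisted propargylic O-alkylation of a phenoxide with a tertiary propargylic chloride is the standard entry to aryl 1,1-dimethylpropargyl ethers.

Step 3
Reactants: 5 3-(3-methylbut-2-en-1-yl)-4-[(2-methylbut-3-yn-2-yl)oxy]benzaldehyde
Product: 8 2,2-dimethyl-8-(3-methylbut-2-en-1-yl)-2H-chromene-6-carbaldehyde, via allenylphenol 6 (not isolated), via ortho-quinone methide 7 (not isolated)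
Conditions: PhNEt2, 180 °C
Reagents that add atoms: none
Why: A thermal aromatic propargyl Claisen rearrangement to the only free ortho position, followed by a 1,5-hydrogen shift and a 6π oxa-electrocyclisation, is the standard construction of a 2,2-dimethyl-2H-chromene.

Step 4
Reactants: 9 methyl 2,4-dihydroxybenzoate; 4 3-chloro-3-methylbut-1-yne
Product: 10 methyl 2-hydroxy-4-[(2-methylbut-3-yn-2-yl)oxy]benzoate
Conditions: 4, K2CO3, KI, CuI (cat.), acetone, reflux
Reagents that add atoms: 3-chloro-3-methylbut-1-yne 4, CC(C)(Cl)C#C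
Why: The same copper-assisted propargylic etherification should be selective for the 4-OH because the 2-OH is held in the hydrogen bond to the ester carbonyl.

Step 5
Reactants: 10 methyl 2-hydroxy-4-[(2-methylbut-3-yn-2-yl)oxy]benzoate
Product: 11 methyl 2-hydroxy-4-[(2-methylbut-3-en-2-yl)oxy]benzoate
Conditions: H2 (1 atm), Pd/CaCO3 poisoned with Pb(OAc)2 (Lindlar catalyst), quinoline, EtOAc, rt
Reagents that add atoms: none
Why: Lindlar semihydrogenation of the terminal alkyne should stop at the 1,1-dimethylallyl ether.

Step 6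
Reactants: 11 methyl 2-hydroxy-4-[(2-methylbut-3-en-2-yl)oxy]benzoate
Product: 13 methyl 2,4-dihydroxy-3-(3-methylbut-2-en-1-yl)benzoate, via cyclohexadienone 12 (not isolated)
Conditions: PhNEt2, 140 °C
Reagents that add atoms: none
Why: The aromatic Claisen rearrangement of the 1,1-dimethylallyl ether should deliver the prenyl group to C3, the ortho position favoured by the bond fixation of the chelated salicylate, and dienone 12 then enolises.

Step 7
Reactants: 13 methyl 2,4-dihydroxy-3-(3-methylbut-2-en-1-yl)benzoate
Product: 14 2,4-dihydroxy-3-(3-methylbut-2-en-1-yl)benzoic acid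
Conditions: KOH, MeOH/H2O, 60 °C; then cold 1 M HCl to pH 3
Reagents that add atoms: potassium hydroxide, [K+].[OH-] (its oxygen becomes the acid OH)
Why: Saponification of the methyl ester, with cold acidification to avoid decarboxylation and acid cyclisation of the ortho-prenylphenol.

Step 8
Reactants: 14 2,4-dihydroxy-3-(3-methylbut-2-en-1-yl)benzoic acid
Product: 16 2-hydroxy-3-(3-methylbut-2-en-1-yl)-4-[(triisopropylsilyl)oxy]benzoic acid, via bis(triisopropylsilyl) derivative 15 (not isolated)
Conditions: TIPSCl (2.2 equiv), imidazole, DMF, rt; then AcOH/THF/H2O (3:1:1), rt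
Reagents that add atoms: triisopropylsilyl chloride, CC(C)[Si](Cl)(C(C)C)C(C)C
Why: Silylation should take the carboxylic acid and the 4-OH but not the chelated, doubly flanked 2-OH, and mild aqueous acid then hydrolyses only the much more labile silyl ester.

Step 9
Reactants: 16 2-hydroxy-3-(3-methylbut-2-en-1-yl)-4-[(triisopropylsilyl)oxy]benzoic acid; 8 2,2-dimethyl-8-(3-methylbut-2-en-1-yl)-2H-chromene-6-carbaldehyde
Product: 18 rac-2-[2,2-dimethyl-8-(3-methylbut-2-en-1-yl)-2H-chromen-6-yl]-8-(3-methylbut-2-en-1-yl)-7-[(triisopropylsilyl)oxy]-4H-1,3-benzodioxin-4-one, via bis(trimethylsilyl) derivative 17 (not isolated)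
Conditions: HMDS, 60 °C, then evaporate; 8, TMSOTf (10 mol%), CH2Cl2, −78 °C; pyridine quench
Reagents that add atoms: hexamethyldisilazane, C[Si](C)(C)N[Si](C)(C)C (gives the two Me3Si groups of intermediate 17; none of its atoms remain in 18)
Why: Silyl triflate-catalysed acetalisation of a bis-silylated hydroxy acid with an aldehyde (the union stage of the Petasis–Ferrier tactic) should close the temporary dioxinone ring at low temperature, with hexamethyldisiloxane as the only by-product and a racemic acetal centre that is erased later.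

Step 10
Reactants: 18 rac-2-[2,2-dimethyl-8-(3-methylbut-2-en-1-yl)-2H-chromen-6-yl]-8-(3-methylbut-2-en-1-yl)-7-[(triisopropylsilyl)oxy]-4H-1,3-benzodioxin-4-one
Product: 19 rac-2-[2,2-dimethyl-8-(3-methylbut-2-en-1-yl)-2H-chromen-6-yl]-4-methylidene-8-(3-methylbut-2-en-1-yl)-7-[(triisopropylsilyl)oxy]-4H-1,3-benzodioxine
Conditions: Cp2TiMe2 (2 equiv), toluene/THF, 65 °C, dark; filtration through basic alumina, used at once
Reagents that add atoms: dimethyltitanocene, C[Ti](C)(C1C=CC=C1)C1C=CC=C1 (adds CH2)
Why: Petasis methylenation through Cp2Ti=CH2 is established for aryl esters and 1,3-dioxan-4-ones, leaves trisubstituted alkenes and silyl ethers alone, and gives an exocyclic enol ether that cannot isomerise because C4 has no ring hydrogen next to it.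

Step 11
Reactants: 19 rac-2-[2,2-dimethyl-8-(3-methylbut-2-en-1-yl)-2H-chromen-6-yl]-4-methylidene-8-(3-methylbut-2-en-1-yl)-7-[(triisopropylsilyl)oxy]-4H-1,3-benzodioxine
Product: 21 (2S)-2-[2,2-dimethyl-8-(3-methylbut-2-en-1-yl)-2H-chromen-6-yl]-8-(3-methylbut-2-en-1-yl)-7-[(triisopropylsilyl)oxy]-2,3-dihydro-4H-chromen-4-one, via silyl enol ether oxocarbenium ion pair 20 (not isolated)
Conditions: chiral imidodiphosphorimidate Brønsted acid (IDPi: two 3,3'-diaryl-BINOL units, N-triflyl groups; 3 mol%) premixed with methallyltrimethylsilane (10 mol%), toluene/CH2Cl2, 4 Å MS, −60 °C; Et3N quench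
Reagents that add atoms: methallyltrimethylsilane, CC(=C)C[Si](C)(C)C (source of the Me3Si group of intermediate 20; none of its atoms remain in 21)
Why: Proposed new method: the silylium ion pair Me3Si+·X*− (X*− is the confined chiral IDPi anion, made in the flask from the acid and methallyltrimethylsilane) silylates the enol-ether oxygen O3 of racemic 19 and breaks the C2–O3 acetal bond to give the achiral ion pair 20, whose silyl enol ether carbon C3 then adds to the oxocarbenium carbon C2, after which the Me3Si group leaves the new C4 carbonyl oxygen for the next molecule of 19. The closest known reaction types are the Me2AlCl- or silyl triflate-promoted Petasis–Ferrier (O-to-C) rearrangements of cyclic enol acetals to pyranones and the chiral-anion (IDPi) controlled additions of silyl enol ethers and alkenes (Prins cyclisation) to oxocarbenium ions; their combination on a benzo-fused 4-methylidene-1,3-dioxine is new. Ring C closes by a 6-(enolendo)-endo-trig attack of C3 on the O1=C2 oxocarbenium, so that ring oxygen O3 of the temporary dioxine is exchanged for carbon C3 and becomes the C4 carbonyl oxygen. The only stereocentre, C2, is created at the planar cation, so both enantiomers of 19 converge, and the (S) configuration follows from attack on the Si face of C2 (O1 > ring B > H), the face the chiral anion has to leave open; which catalyst antipode does this is to be established on a model acetal. The step needs ionisation of C2–O3 and not C2–O1, C- and not O-recombination, and attack by C3 and not by the C8 prenyl alkene (Prins): the para chromene oxygen of ring B makes C2 easy to ionise and only loss of the silyl enol ether oxygen leads to a cation with an internal carbon nucleophile, C–C bond formation is irreversible because it gives the C4=O bond, and the tethered silyl enol ether is far more nucleophilic than a trisubstituted alkene. Proton-free conditions at −60 °C should keep the prenyl groups, the chromene and the aryl silyl ether intact and prevent ring opening of the product at C2.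

Step 12
Reactants: 21 (2S)-2-[2,2-dimethyl-8-(3-methylbut-2-en-1-yl)-2H-chromen-6-yl]-8-(3-methylbut-2-en-1-yl)-7-[(triisopropylsilyl)oxy]-2,3-dihydro-4H-chromen-4-one
Product: 22 (2S)-2-[2,2-dimethyl-8-(3-methylbut-2-en-1-yl)-2H-chromen-6-yl]-7-hydroxy-8-(3-methylbut-2-en-1-yl)-2,3-dihydro-4H-chromen-4-one
Conditions: TBAF, AcOH (1:1), THF, 0 °C
Reagents that add atoms: none
Why: Fluoride cleavage of the aryl silyl ether, buffered with acetic acid so that the base-sensitive C2 centre (retro-oxa-Michael ring opening) should not racemise.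

**Compound list**

1 | 4-hydroxybenzaldehyde | O=Cc1ccc(O)cc1 | starting material
2 | prenyl bromide (1-bromo-3-methylbut-2-ene) | CC(C)=CCBr | starting material
3 | 4-hydroxy-3-(3-methylbut-2-en-1-yl)benzaldehyde | CC(C)=CCc1cc(C=O)ccc1O | intermediate
4 | 3-chloro-3-methylbut-1-yne | CC(C)(Cl)C#C | starting material
5 | 3-(3-methylbut-2-en-1-yl)-4-[(2-methylbut-3-yn-2-yl)oxy]benzaldehyde | CC(C)=CCc1cc(C=O)ccc1OC(C)(C)C#C | intermediate
6 | 4-hydroxy-3-(3-methylbuta-1,2-dien-1-yl)-5-(3-methylbut-2-en-1-yl)benzaldehyde (allenylphenol) | CC(C)=CCc1cc(C=O)cc(C=C=C(C)C)c1O | intermediate (not isolated)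
7 | 3-(3-methylbut-2-en-1-ylidene)-5-(3-methylbut-2-en-1-yl)-4-oxocyclohexa-1,5-diene-1-carbaldehyde (ortho-quinone methide) | CC(C)=CCC1=CC(C=O)=CC(=CC=C(C)C)C1=O | intermediate (not isolated)
8 | 2,2-dimethyl-8-(3-methylbut-2-en-1-yl)-2H-chromene-6-carbaldehyde | CC(C)=CCc1cc(C=O)cc2c1OC(C)(C)C=C2 | intermediate
9 | methyl 2,4-dihydroxybenzoate | COC(=O)c1ccc(O)cc1O | starting material
10 | methyl 2-hydroxy-4-[(2-methylbut-3-yn-2-yl)oxy]benzoate | COC(=O)c1ccc(OC(C)(C)C#C)cc1O | intermediate
11 | methyl 2-hydroxy-4-[(2-methylbut-3-en-2-yl)oxy]benzoate | COC(=O)c1ccc(OC(C)(C)C=C)cc1O | intermediate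
12 | methyl 2-hydroxy-3-(3-methylbut-2-en-1-yl)-4-oxocyclohexa-1,5-diene-1-carboxylate (cyclohexadienone) | COC(=O)C1=C(O)C(CC=C(C)C)C(=O)C=C1 | intermediate (not isolated)
13 | methyl 2,4-dihydroxy-3-(3-methylbut-2-en-1-yl)benzoate | COC(=O)c1ccc(O)c(CC=C(C)C)c1O | intermediate
14 | 2,4-dihydroxy-3-(3-methylbut-2-en-1-yl)benzoic acid | OC(=O)c1ccc(O)c(CC=C(C)C)c1O | intermediate
15 | triisopropylsilyl 2-hydroxy-3-(3-methylbut-2-en-1-yl)-4-[(triisopropylsilyl)oxy]benzoate | CC(C)[Si](C(C)C)(C(C)C)OC(=O)c1ccc(O[Si](C(C)C)(C(C)C)C(C)C)c(CC=C(C)C)c1O | intermediate (not isolated)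
16 | 2-hydroxy-3-(3-methylbut-2-en-1-yl)-4-[(triisopropylsilyl)oxy]benzoic acid | OC(=O)c1ccc(O[Si](C(C)C)(C(C)C)C(C)C)c(CC=C(C)C)c1O | intermediate
17 | trimethylsilyl 3-(3-methylbut-2-en-1-yl)-4-[(triisopropylsilyl)oxy]-2-[(trimethylsilyl)oxy]benzoate | C[Si](C)(C)OC(=O)c1ccc(O[Si](C(C)C)(C(C)C)C(C)C)c(CC=C(C)C)c1O[Si](C)(C)C | intermediate (not isolated)
18 | rac-2-[2,2-dimethyl-8-(3-methylbut-2-en-1-yl)-2H-chromen-6-yl]-8-(3-methylbut-2-en-1-yl)-7-[(triisopropylsilyl)oxy]-4H-1,3-benzodioxin-4-one | CC(C)=CCc1cc(C2OC(=O)c3ccc(O[Si](C(C)C)(C(C)C)C(C)C)c(CC=C(C)C)c3O2)cc2c1OC(C)(C)C=C2 | intermediate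
19 | rac-2-[2,2-dimethyl-8-(3-methylbut-2-en-1-yl)-2H-chromen-6-yl]-4-methylidene-8-(3-methylbut-2-en-1-yl)-7-[(triisopropylsilyl)oxy]-4H-1,3-benzodioxine | CC(C)=CCc1cc(C2OC(=C)c3ccc(O[Si](C(C)C)(C(C)C)C(C)C)c(CC=C(C)C)c3O2)cc2c1OC(C)(C)C=C2 | intermediate
20 | ring-opened silyl enol ether/aryl oxocarbenium ion (cation shown; counter-ion is the chiral IDPi anion) | C=C(O[Si](C)(C)C)c1ccc(O[Si](C(C)C)(C(C)C)C(C)C)c(CC=C(C)C)c1[O+]=Cc1cc(CC=C(C)C)c2OC(C)(C)C=Cc2c1 | intermediate (not isolated)
21 | (2S)-2-[2,2-dimethyl-8-(3-methylbut-2-en-1-yl)-2H-chromen-6-yl]-8-(3-methylbut-2-en-1-yl)-7-[(triisopropylsilyl)oxy]-2,3-dihydro-4H-chromen-4-one | CC(C)=CCc1cc([C@@H]2CC(=O)c3ccc(O[Si](C(C)C)(C(C)C)C(C)C)c(CC=C(C)C)c3O2)cc2c1OC(C)(C)C=C2 | intermediate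
22 | (2S)-2-[2,2-dimethyl-8-(3-methylbut-2-en-1-yl)-2H-chromen-6-yl]-7-hydroxy-8-(3-methylbut-2-en-1-yl)-2,3-dihydro-4H-chromen-4-one | CC(C)=CCc1cc([C@@H]2CC(=O)c3ccc(O)c(CC=C(C)C)c3O2)cc2c1OC(C)(C)C=C2 | target

**Step count and risks**

Total step count: 12 (steps 1–3 for the ring B aldehyde, steps 4–8 for the ring A acid, steps 9–12 after convergence).
Longest linear sequence: 9 steps (steps 4–12, from methyl 2,4-dihydroxybenzoate).

Steps most likely to fail:

1. Step 11 (Proposed new method). What may go wrong: the chiral anion may discriminate the two faces of the oxocarbenium ion poorly, silyl turnover may stall on the basic product carbonyl, or the cation may be intercepted by the neighbouring C8 prenyl alkene or by adventitious water. The fallback uses known chemistry, sets out from 19 and comes back at 21. Enol acetal 19 would be treated with Me2AlCl in CH2Cl2 at −78 °C, the established aluminium-mediated Petasis–Ferrier rearrangement, to give the racemic silyl-protected flavanone F1. F1 would then be resolved kinetically by asymmetric transfer hydrogenation (RuCl(p-cymene)[(R,R)-TsDPEN], HCO2H/Et3N, EtOAc, rt, stopped near half conversion). The (2R) enantiomer should be reduced to the cis-(2R,4R)-flavan-4-ol F2, and the unreacted (2S) ketone 21 would be separated by chromatography and carried into step 12.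

2. Step 9. What may go wrong: incomplete silylation of the chelated, doubly flanked 2-OH, or ionisation of the donor-substituted acetal as it forms under the silyl triflate, leading to reversion, oligomerisation or attack on the electron-rich chromene alkene. The fallback sets out from 8 and 16 and comes back at 18. Aldehyde 8 would be converted with HC(OMe)3 and catalytic PPTS in MeOH into its dimethyl acetal F3. F3 would then undergo acetal exchange with hydroxy acid 16 under catalytic PPTS in toluene at 50 °C under reduced pressure, with removal of methanol, to give 18 under thermodynamic control and without a silyl Lewis acid.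

3. Step 1. What may go wrong: competing O-alkylation and double C-alkylation of the phenoxide, leaving little mono-ortho-prenyl product. The fallback sets out from 1 and comes back at 3. Phenol 1 would be etherified with 4 (K2CO3, KI, CuI cat., acetone, reflux) to the propargyl ether F4. F4 would be semihydrogenated (H2, Pd/CaCO3 poisoned with Pb(OAc)2, quinoline) to the 1,1-dimethylallyl ether F5. F5 would be heated in PhNEt2 at 140 °C, where the aromatic Claisen rearrangement should pass through the cyclohexadienone F6 (not isolated) and give 3 with complete ortho regiocontrol.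

**Further compounds**

F1 | step 11 | rac-2-[2,2-dimethyl-8-(3-methylbut-2-en-1-yl)-2H-chromen-6-yl]-8-(3-methylbut-2-en-1-yl)-7-[(triisopropylsilyl)oxy]-2,3-dihydro-4H-chromen-4-one | CC(C)=CCc1cc(C2CC(=O)c3ccc(O[Si](C(C)C)(C(C)C)C(C)C)c(CC=C(C)C)c3O2)cc2c1OC(C)(C)C=C2
F2 | step 11 | (2R,4R)-2-[2,2-dimethyl-8-(3-methylbut-2-en-1-yl)-2H-chromen-6-yl]-8-(3-methylbut-2-en-1-yl)-7-[(triisopropylsilyl)oxy]-3,4-dihydro-2H-chromen-4-ol | CC(C)=CCc1cc([C@H]2C[C@@H](O)c3ccc(O[Si](C(C)C)(C(C)C)C(C)C)c(CC=C(C)C)c3O2)cc2c1OC(C)(C)C=C2
F3 | step 9 | 6-(dimethoxymethyl)-2,2-dimethyl-8-(3-methylbut-2-en-1-yl)-2H-chromene | COC(OC)c1cc(CC=C(C)C)c2OC(C)(C)C=Cc2c1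
F4 | step 1 | 4-[(2-methylbut-3-yn-2-yl)oxy]benzaldehyde | C#CC(C)(C)Oc1ccc(C=O)cc1
F5 | step 1 | 4-[(2-methylbut-3-en-2-yl)oxy]benzaldehyde | C=CC(C)(C)Oc1ccc(C=O)cc1
F6 | step 1 | 5-(3-methylbut-2-en-1-yl)-4-oxocyclohexa-1,5-diene-1-carbaldehyde (cyclohexadienone, not isolated) | CC(C)=CCC1C=C(C=O)C=CC1=O
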